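**Plan**

Numbering: the flavanone unit is unprimed (benzo ring A, pyranone ring C); the flavan unit is primed (rings A' and C').

1. Retrosynthesis: the 5-O-methyl and 7'-O-benzyl ethers are cleaved last and the C2–C3 single bond is taken back to a flavone double bond. Ring C is then cut at C4a–C4, C4–C3 and O1–C2 into an ortho-iodophenol, CO and phenylacetylene. The flavan is cut at C4'–C6, C4'–C4a' and O1'–C2'.
2. Enabling feature: before ring C exists, ring A is a 3,5-dimethoxyphenol carrying the flavanyl group para to the hydroxyl. Its two carbons ortho to the hydroxyl (the later C4a and C8) are equivalent about the C6–C8a axis. Iodination is therefore unambiguous and fixes the 6-linkage, and O1 and C4a are in place to take up C4 (from CO) and C3–C2 (from the alkyne).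
3. Forward: ring A' is oxygenated at C8' and benzylated, the O1'–C2' ether is made, ring C' is closed and ring A attached in one acid step. Ring A is then iodinated, ring C annulated and reduced, and the two ethers cleaved.
4. Stereochemistry: C2' (S) comes from (R)-1-phenylbut-3-en-1-ol by Mitsunobu inversion. C4' (S, trans to the 2'-phenyl) comes from substrate control in the arylation of the flavan-4-yl cation. C2 (R) comes from a chiral ruthenium carbene hydrogenation catalyst.

Key step: step 12

Assumption: (R)-1-phenylbut-3-en-1-ol is taken as a commercial single enantiomer, and the carbene ligand antipode that leads to 2R in step 13 is taken to be the (S,S)-form, to be confirmed on 5,7-dimethoxyflavone before use.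

**Route**

Step 1
Reactants: 1 5-methoxyresorcinol
Product: 2 1-methoxy-3,5-bis(methoxymethoxy)benzene
Conditions: MOMCl (2.5 equiv), i-Pr2NEt, CH2Cl2, 0 °C → rt
Reagents that add atoms: chloromethyl methyl ether, COCCl
Why: O-alkylation of both phenols with the chloromethyl ether (MOM protection) is routine and provides the two chelating directing groups needed for step 2.

Step 2
Reactants: 2 1-methoxy-3,5-bis(methoxymethoxy)benzene
Product: 5 4-methoxy-2,6-bis(methoxymethoxy)phenol, via aryllithium 3 (not isolated), via lithium aryltrimethoxyborate 4 (not isolated)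
Conditions: n-BuLi, TMEDA, THF, 0 °C; B(OMe)3, −78 °C → rt; AcOH, 30% H2O2, 0 °C → rt
Reagents that add atoms: hydrogen peroxide, OO (the phenol oxygen); n-butyllithium, [Li]CCCC, and trimethyl borate, COB(OC)OC, leave atoms only in intermediates 3 and 4
Why: Directed ortho-metalation should occur at the carbon flanked by the two methoxymethoxy groups, which chelate lithium better than the methoxy group, and the borate is oxidised with aryl migration from boron to oxygen to give the phenol that becomes the 8'-oxygen.

Step 3
Reactants: 5 4-methoxy-2,6-bis(methoxymethoxy)phenol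
Product: 6 2,5-dimethoxy-1,3-bis(methoxymethoxy)benzene
Conditions: MeI, K2CO3, DMF, rt
Reagents that add atoms: iodomethane, CI
Why: Williamson O-methylation of the single free phenol fixes the future 8'-methoxy group.

Step 4
Reactants: 6 2,5-dimethoxy-1,3-bis(methoxymethoxy)benzene
Product: 7 2,5-dimethoxybenzene-1,3-diol
Conditions: HCl (cat.), MeOH, 50 °C
Reagents that add atoms: none
Why: Acid-catalysed acetal exchange with methanol removes both MOM groups and leaves the aryl methyl ethers untouched.

Step 5
Reactants: 7 2,5-dimethoxybenzene-1,3-diol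
Product: 8 3-(benzyloxy)-2,5-dimethoxyphenol
Conditions: BnBr (0.5 equiv relative to 7), K2CO3, DMF, rt; unreacted 7 recovered and recycled
Reagents that add atoms: benzyl bromide, BrCc1ccccc1
Why: Williamson mono-benzylation of a symmetric diol, run with the diol in excess so that the mono-ether should predominate, differentiates the future O7' (benzylated) from O1' (free).

Step 6
Reactants: 8 3-(benzyloxy)-2,5-dimethoxyphenol; 9 (R)-1-phenylbut-3-en-1-ol
Product: 10 1-(benzyloxy)-2,5-dimethoxy-3-{[(1S)-1-phenylbut-3-en-1-yl]oxy}benzene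
Conditions: PPh3, DIAD, toluene, 0 °C → rt
Reagents that add atoms: none
Why: In the Mitsunobu etherification the phenoxide displaces the activated benzylic oxygen in an SN2 manner, so the (R)-carbinol should give the (S)-aryl ether that becomes C2', with toluene at low temperature disfavouring ionisation.

Step 7
Reactants: 10 1-(benzyloxy)-2,5-dimethoxy-3-{[(1S)-1-phenylbut-3-en-1-yl]oxy}benzene
Product: 12 (3S)-3-[3-(benzyloxy)-2,5-dimethoxyphenoxy]-3-phenylpropanal, via vicinal diol 11 (not isolated)
Conditions: OsO4 (2 mol %), NaIO4, 2,6-lutidine, dioxane–H2O, rt; crude aldehyde used at once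
Reagents that add atoms: osmium tetroxide, O=[Os](=O)(=O)=O (catalytic carrier of the oxygen), kept in turnover by sodium periodate, [Na+].[O-]I(=O)(=O)=O
Why: In this Lemieux–Johnson oxidation OsO4 dihydroxylates the terminal alkene in preference to the arenes and periodate cleaves the diol, while the lutidine buffer should keep the β-aryloxy aldehyde from eliminating the phenol.

Step 8
Reactants: 13 3,5-dimethoxyphenol
Product: 14 (3,5-dimethoxyphenoxy)triisopropylsilane
Conditions: TIPSCl, imidazole, DMF, rt
Reagents that add atoms: chlorotriisopropylsilane, CC(C)[Si](Cl)(C(C)C)C(C)C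
Why: Silylation of the phenol gives a bulky silyl ether that still activates the para carbon between the two methoxy groups but shields both ortho carbons.

Step 9
Reactants: 12 (3S)-3-[3-(benzyloxy)-2,5-dimethoxyphenoxy]-3-phenylpropanal; 14 (3,5-dimethoxyphenoxy)triisopropylsilane
Product: 16 {4-[(2S,4S)-7-(benzyloxy)-5,8-dimethoxy-2-phenylchroman-4-yl]-3,5-dimethoxyphenoxy}triisopropylsilane (2,4-trans), via flavan-4-ol 15 (not isolated)
Conditions: 12 and 14 (3 equiv) premixed, BF3·OEt2 (0.3 equiv), CH2Cl2, −40 → 0 °C
Reagents that add atoms: none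
Why: In this tandem Friedel–Crafts reaction the acid-activated aldehyde is attacked by the only free carbon ortho to the ether oxygen of ring A' (ring C' closes to 15), the electron-rich benzylic alcohol ionises to the flavan-4-yl cation, and 14 should add through its carbon para to the silyloxy group on the face anti to the pseudo-equatorial 2'-phenyl group (axial attack on the half-chair), which sets C4' trans to C2'.

Step 10
Reactants: 16 {4-[(2S,4S)-7-(benzyloxy)-5,8-dimethoxy-2-phenylchroman-4-yl]-3,5-dimethoxyphenoxy}triisopropylsilane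
Product: 17 4-[(2S,4S)-7-(benzyloxy)-5,8-dimethoxy-2-phenylchroman-4-yl]-3,5-dimethoxyphenol
Conditions: TBAF, AcOH, THF, 0 °C
Reagents that add atoms: none
Why: Fluoride cleaves the aryl silyl ether (desilylation) and the acetic acid buffer keeps the electron-rich phenoxide from oxidising.

Step 11
Reactants: 17 4-[(2S,4S)-7-(benzyloxy)-5,8-dimethoxy-2-phenylchroman-4-yl]-3,5-dimethoxyphenol
Product: 18 4-[(2S,4R)-7-(benzyloxy)-5,8-dimethoxy-2-phenylchroman-4-yl]-2-iodo-3,5-dimethoxyphenol (unchanged 2,4-trans geometry; the C4 descriptor changes only because iodine raises the priority of ring A)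
Conditions: I2 (1.0 equiv), NaHCO3, THF–H2O, 0 °C
Reagents that add atoms: iodine, II
Why: Electrophilic aromatic iodination through the phenoxide should be far faster on ring A than on the ether-only ring A', and because the two carbons ortho to the hydroxyl are equivalent one equivalent of iodine can give only this mono-iodide.

Step 12
Reactants: 18 4-[(2S,4R)-7-(benzyloxy)-5,8-dimethoxy-2-phenylchroman-4-yl]-2-iodo-3,5-dimethoxyphenol; 19 carbon monoxide; 20 phenylacetylene
Product: 23 6-[(2S,4S)-7-(benzyloxy)-5,8-dimethoxy-2-phenylchroman-4-yl]-5,7-dimethoxy-2-phenyl-4H-chromen-4-one, via ortho-hydroxyaryl ynone 21 (not isolated), via diethylamino enone 22 (not isolated)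
Conditions: PdCl2(PPh3)2 (5 mol %), CO (20 bar), 20 (2 equiv), Et2NH, 120 °C, autoclave
Reagents that add atoms: diethylamine, CCNCC (held only in intermediate 22 and released on ring closure)
Why: The C–I bond of 18 adds oxidatively to zerovalent palladium formed in situ from PdCl2(PPh3)2, CO inserts to give an aroylpalladium species, and this couples with the diethylamine-activated alkyne (copper-free carbonylative Sonogashira coupling) to ynone 21. Diethylamine then adds to the ynone to give enaminone 22, and the ortho phenoxide attacks the amine-bearing carbon and expels the amine, so that C4a–C4, C4–C3 and O1–C2 are all made in one flask. The closest known reaction is the palladium-catalysed carbonylative annulation of ortho-iodophenols, methoxy-substituted ones included, with terminal alkynes to flavones. The one ring closed is ring C, by a net 6-endo-dig closure that runs as conjugate addition–elimination on the enaminone and is preferred over 5-exo-dig closure to an aurone because the secondary amine occupies the β-carbon first. No stereocentre is formed and C2' and C4' are not touched. The step needs CO insertion to outrun direct alkynylation (which would end in a benzofuran), which the CO pressure and the doubly flanked iodide should secure, and it needs no C6-against-C8 choice, because the iodine could only have entered one of two equivalent carbons.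

Step 13
Reactants: 23 6-[(2S,4S)-7-(benzyloxy)-5,8-dimethoxy-2-phenylchroman-4-yl]-5,7-dimethoxy-2-phenyl-4H-chromen-4-one
Product: 24 (2R)-6-[(2S,4S)-7-(benzyloxy)-5,8-dimethoxy-2-phenylchroman-4-yl]-5,7-dimethoxy-2-phenylchroman-4-ol (C4 carbinol epimers)
Conditions: Ru(cod)(2-methylallyl)2 (5 mol %), 1,3-bis[(1S)-1-(naphthalen-1-yl)ethyl]-4,5-dihydroimidazolium tetrafluoroborate (10 mol %), KOt-Bu (12 mol %), H2 (100 bar), toluene, 25 °C
Reagents that add atoms: none
Why: Asymmetric hydrogenation of the flavone C2=C3 bond by a chiral ruthenium N-heterocyclic-carbene catalyst, a reaction type established for flavones, should set C2 (R) by catalyst control independently of the remote C2' and C4' centres, and the accompanying reduction of C4=O is undone in step 14; any (2S) epimer would be a diastereomer and separable.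

Step 14
Reactants: 24 (2R)-6-[(2S,4S)-7-(benzyloxy)-5,8-dimethoxy-2-phenylchroman-4-yl]-5,7-dimethoxy-2-phenylchroman-4-ol
Product: 25 (2R)-6-[(2S,4S)-7-(benzyloxy)-5,8-dimethoxy-2-phenylchroman-4-yl]-5,7-dimethoxy-2-phenylchroman-4-one
Conditions: Dess–Martin periodinane, pyridine, CH2Cl2, 0 °C → rt
Reagents that add atoms: none
Why: Dess–Martin oxidation of the secondary benzylic alcohol under pyridine buffering should give the ketone without acid or base strong enough to open the flavanone ring or epimerise C2, and any 25 already formed in step 13 passes through unchanged.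

Step 15
Reactants: 25 (2R)-6-[(2S,4S)-7-(benzyloxy)-5,8-dimethoxy-2-phenylchroman-4-yl]-5,7-dimethoxy-2-phenylchroman-4-one
Product: 26 (2R)-5-hydroxy-6-[(2S,4S)-7-hydroxy-5,8-dimethoxy-2-phenylchroman-4-yl]-7-methoxy-2-phenylchroman-4-one
Conditions: BCl3, C6HMe5 (pentamethylbenzene), CH2Cl2, −78 → 0 °C; MeOH, then aqueous work-up
Reagents that add atoms: none
Why: BCl3 chelated between C4=O and the 5-methoxy oxygen cleaves that one methyl ether (chelation-controlled demethylation) and also cleaves the benzyl ether with pentamethylbenzene trapping the benzyl cation, while the unchelated 7-, 5'- and 8'-methoxy groups should survive at low temperature.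

**Compound list**

1 | 5-methoxyresorcinol | COc1cc(O)cc(O)c1 | starting material
2 | 1-methoxy-3,5-bis(methoxymethoxy)benzene | COCOc1cc(OC)cc(OCOC)c1 | intermediate
3 | [4-methoxy-2,6-bis(methoxymethoxy)phenyl]lithium | [Li]c1c(OCOC)cc(OC)cc1OCOC | intermediate
4 | lithium trimethoxy[4-methoxy-2,6-bis(methoxymethoxy)phenyl]borate | [Li+].CO[B-](OC)(OC)c1c(OCOC)cc(OC)cc1OCOC | intermediate
5 | 4-methoxy-2,6-bis(methoxymethoxy)phenol | COCOc1cc(OC)cc(OCOC)c1O | intermediate
6 | 2,5-dimethoxy-1,3-bis(methoxymethoxy)benzene | COCOc1cc(OC)cc(OCOC)c1OC | intermediate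
7 | 2,5-dimethoxybenzene-1,3-diol | COc1cc(O)c(OC)c(O)c1 | intermediate
8 | 3-(benzyloxy)-2,5-dimethoxyphenol | COc1cc(O)c(OC)c(OCc2ccccc2)c1 | intermediate
9 | (R)-1-phenylbut-3-en-1-ol | C=CC[C@@H](O)c1ccccc1 | starting material
10 | 1-(benzyloxy)-2,5-dimethoxy-3-{[(1S)-1-phenylbut-3-en-1-yl]oxy}benzene | C=CC[C@H](Oc1cc(OC)cc(OCc2ccccc2)c1OC)c1ccccc1 | intermediate
11 | (4S)-4-[3-(benzyloxy)-2,5-dimethoxyphenoxy]-4-phenylbutane-1,2-diol (both C2 epimers) | OCC(O)C[C@H](Oc1cc(OC)cc(OCc2ccccc2)c1OC)c1ccccc1 | intermediate
12 | (3S)-3-[3-(benzyloxy)-2,5-dimethoxyphenoxy]-3-phenylpropanal | O=CC[C@H](Oc1cc(OC)cc(OCc2ccccc2)c1OC)c1ccccc1 | intermediate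
13 | 3,5-dimethoxyphenol | COc1cc(O)cc(OC)c1 | starting material
14 | (3,5-dimethoxyphenoxy)triisopropylsilane | COc1cc(OC)cc(O[Si](C(C)C)(C(C)C)C(C)C)c1 | intermediate
15 | (2S)-7-(benzyloxy)-5,8-dimethoxy-2-phenylchroman-4-ol (both C4 epimers) | OC1C[C@@H](c2ccccc2)Oc2c(OC)c(OCc3ccccc3)cc(OC)c21 | intermediate
16 | {4-[(2S,4S)-7-(benzyloxy)-5,8-dimethoxy-2-phenylchroman-4-yl]-3,5-dimethoxyphenoxy}triisopropylsilane (2,4-trans) | COc1cc(O[Si](C(C)C)(C(C)C)C(C)C)cc(OC)c1[C@@H]1C[C@@H](c2ccccc2)Oc2c(OC)c(OCc3ccccc3)cc(OC)c21 | intermediate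
17 | 4-[(2S,4S)-7-(benzyloxy)-5,8-dimethoxy-2-phenylchroman-4-yl]-3,5-dimethoxyphenol | COc1cc(O)cc(OC)c1[C@@H]1C[C@@H](c2ccccc2)Oc2c(OC)c(OCc3ccccc3)cc(OC)c21 | intermediate
18 | 4-[(2S,4R)-7-(benzyloxy)-5,8-dimethoxy-2-phenylchroman-4-yl]-2-iodo-3,5-dimethoxyphenol (2,4-trans) | COc1cc(O)c(I)c(OC)c1[C@@H]1C[C@@H](c2ccccc2)Oc2c(OC)c(OCc3ccccc3)cc(OC)c21 | intermediate
19 | carbon monoxide | [C-]#[O+] | starting material
20 | phenylacetylene | C#Cc1ccccc1 | starting material
21 | 1-{3-[(2S,4S)-7-(benzyloxy)-5,8-dimethoxy-2-phenylchroman-4-yl]-6-hydroxy-2,4-dimethoxyphenyl}-3-phenylprop-2-yn-1-one | COc1cc(O)c(C(=O)C#Cc2ccccc2)c(OC)c1[C@@H]1C[C@@H](c2ccccc2)Oc2c(OC)c(OCc3ccccc3)cc(OC)c21 | intermediate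
22 | 3-(diethylamino)-1-{3-[(2S,4S)-7-(benzyloxy)-5,8-dimethoxy-2-phenylchroman-4-yl]-6-hydroxy-2,4-dimethoxyphenyl}-3-phenylprop-2-en-1-one (alkene geometry not defined) | COc1cc(O)c(C(=O)C=C(N(CC)CC)c2ccccc2)c(OC)c1[C@@H]1C[C@@H](c2ccccc2)Oc2c(OC)c(OCc3ccccc3)cc(OC)c21 | intermediate
23 | 6-[(2S,4S)-7-(benzyloxy)-5,8-dimethoxy-2-phenylchroman-4-yl]-5,7-dimethoxy-2-phenyl-4H-chromen-4-one | COc1cc2OC(c3ccccc3)=CC(=O)c2c(OC)c1[C@@H]1C[C@@H](c2ccccc2)Oc2c(OC)c(OCc3ccccc3)cc(OC)c21 | intermediate
24 | (2R)-6-[(2S,4S)-7-(benzyloxy)-5,8-dimethoxy-2-phenylchroman-4-yl]-5,7-dimethoxy-2-phenylchroman-4-ol (both C4 epimers, 2,4-cis expected to predominate) | COc1cc2O[C@@H](c3ccccc3)CC(O)c2c(OC)c1[C@@H]1C[C@@H](c2ccccc2)Oc2c(OC)c(OCc3ccccc3)cc(OC)c21 | intermediate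
25 | (2R)-6-[(2S,4S)-7-(benzyloxy)-5,8-dimethoxy-2-phenylchroman-4-yl]-5,7-dimethoxy-2-phenylchroman-4-one | COc1cc2c(c(OC)c1[C@@H]1C[C@@H](c3ccccc3)Oc3c(OC)c(OCc4ccccc4)cc(OC)c31)C(=O)C[C@H](c1ccccc1)O2 | intermediate
26 | (2R)-5-hydroxy-6-[(2S,4S)-7-hydroxy-5,8-dimethoxy-2-phenylchroman-4-yl]-7-methoxy-2-phenylchroman-4-one | COc1cc2c(c(O)c1[C@@H]1C[C@@H](c3ccccc3)Oc3c(OC)c(O)cc(OC)c31)C(=O)C[C@H](c1ccccc1)O2 | target

**Step count**

Total step count: 15. Longest linear sequence: 14 steps (steps 1–7 and 9–15, from 1 to 26); step 8 is a one-step branch.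

**Steps most likely to fail**

Step 9. The cation may attack 14 at a carbon between the silyloxy and a methoxy group, the silyl group may be lost under the acid, or 14 may intercept the aldehyde before ring C' closes; each would erode regiochemical or stereochemical purity. The fallback sets out from 12 and replaces 14 by phloroglucinol (benzene-1,3,5-triol, in excess, dioxane–CH2Cl2, same catalytic BF3·OEt2), whose three ring carbons are equivalent, so the arylation can have only one regiochemical outcome and should give the 2-(flavan-4-yl)benzene-1,3,5-triol F1. The hydroxyl para to the flavanyl group, the only one not flanked by it, is then silylated selectively with TIPSCl and imidazole to the mono-silyl ether F2. Methylation of the two remaining hindered hydroxyls (MeI, K2CO3, acetone) comes back to the route at 16.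

Step 13. Facial selectivity at C2=C3 may be poor for a flavone flanked by the 5-methoxy group and the bulky C6 substituent, and further rings may be hydrogenated under pressure. The fallback sets C2 by enantioselective carbon–carbon bond formation instead and sets out from 18. The annulation of step 12, run with ethynyltrimethylsilane in place of 20, should give the trimethylsilyl ynone F3, which loses silicon to diethylamine in the same flask and closes to the 2-unsubstituted chromone F4. Asymmetric conjugate addition of phenylboronic acid catalysed by divalent palladium (Pd(OCOCF3)2, (S)-t-BuPyOx, NH4PF6, water, 1,2-dichloroethane, 60 °C), a reaction known for chromones, should then deliver the phenyl group to C2. The (S)-ligand is expected by analogy with cyclic enones to give 2R, and the antipode would be used otherwise. The fallback comes back to the route at 25, so steps 13 and 14 are bypassed.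

Step 12. Alkynylation of the arylpalladium may occur before CO insertion, followed by closure of the alkynylphenol to a benzofuran, or oxidative addition into the electron-rich, doubly flanked C–I bond of the phenoxide may be slow. The fallback sets out from 18 and masks the phenol: acetylation (Ac2O, pyridine) gives the aryl acetate F5, which is less electron-rich and cannot close to a benzofuran. Carbonylative Sonogashira coupling with 20 (PdCl2(PPh3)2, CO, Et3N, THF) then gives the isolated acetoxy ynone F6. Treatment with Et2NH in DMF cleaves the acetate and cyclises through 21 and 22, coming back to the route at 23.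

**Further compounds**

F1 | step 9 | 2-[(2S,4S)-7-(benzyloxy)-5,8-dimethoxy-2-phenylchroman-4-yl]benzene-1,3,5-triol | Oc1cc(O)c(c(O)c1)[C@@H]1C[C@@H](c2ccccc2)Oc2c(OC)c(OCc3ccccc3)cc(OC)c21
F2 | step 9 | 2-[(2S,4S)-7-(benzyloxy)-5,8-dimethoxy-2-phenylchroman-4-yl]-5-[(triisopropylsilyl)oxy]benzene-1,3-diol | CC(C)[Si](Oc1cc(O)c(c(O)c1)[C@@H]1C[C@@H](c2ccccc2)Oc2c(OC)c(OCc3ccccc3)cc(OC)c21)(C(C)C)C(C)C
F3 | step 13 | 1-{3-[(2S,4S)-7-(benzyloxy)-5,8-dimethoxy-2-phenylchroman-4-yl]-6-hydroxy-2,4-dimethoxyphenyl}-3-(trimethylsilyl)prop-2-yn-1-one | COc1cc(O)c(C(=O)C#C[Si](C)(C)C)c(OC)c1[C@@H]1C[C@@H](c2ccccc2)Oc2c(OC)c(OCc3ccccc3)cc(OC)c21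
F4 | step 13 | 6-[(2S,4S)-7-(benzyloxy)-5,8-dimethoxy-2-phenylchroman-4-yl]-5,7-dimethoxy-4H-chromen-4-one | COc1cc2OC=CC(=O)c2c(OC)c1[C@@H]1C[C@@H](c2ccccc2)Oc2c(OC)c(OCc3ccccc3)cc(OC)c21
F5 | step 12 | 4-[(2S,4R)-7-(benzyloxy)-5,8-dimethoxy-2-phenylchroman-4-yl]-2-iodo-3,5-dimethoxyphenyl acetate | COc1cc(OC(C)=O)c(I)c(OC)c1[C@@H]1C[C@@H](c2ccccc2)Oc2c(OC)c(OCc3ccccc3)cc(OC)c21
F6 | step 12 | 4-[(2S,4S)-7-(benzyloxy)-5,8-dimethoxy-2-phenylchroman-4-yl]-3,5-dimethoxy-2-(3-phenylprop-2-ynoyl)phenyl acetate | COc1cc(OC(C)=O)c(C(=O)C#Cc2ccccc2)c(OC)c1[C@@H]1C[C@@H](c2ccccc2)Oc2c(OC)c(OCc3ccccc3)cc(OC)c21
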